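The route rests on disconnecting the bond between C2 of the pyran (C) ring and C1' of the pyrogallol (B) ring. C2 is bound to the ring oxygen O1 and, at the flav-3-ene level, allylic to C3=C4, so a 2-ethoxy-2H-chromene carrying the 3-O-gallate as an enol ester ionises to an aromatic 1-benzopyrylium ion. Nickel-catalysed enantioselective arylation of this ion with the B-ring boronic acid, which already bears the 4'-O-gallate, forms C2–C1' and sets C2 (R) in one operation, with all carbons of the target in place. One final hydrogenation then adds H2 to C3=C4 anti to the 2-aryl group (2,3-cis) and removes ten benzyl ethers.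

Key step: step 10

Assumption: 3,4,5-tris(benzyloxy)benzoyl chloride (4) is taken as a purchasable reagent; otherwise it is one step from the commercial acid with oxalyl chloride.

Remark: acetal 7 is formed as a racemate at C2, which is of no consequence because C2 is ionised in step 10. The target is (2R,3R), i.e. 2,3-cis.

Step 1
Reactants: 1 3,5-bis(benzyloxy)phenol
Product: 2 1,3-bis(benzyloxy)-5-(prop-2-yn-1-yloxy)benzene
Conditions: propargyl bromide, K2CO3, acetone, reflux
Reagents that add atoms: propargyl bromide, C#CCBr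
Why: Williamson ether synthesis; the phenoxide displaces the primary propargylic bromide by SN2.

Step 2
Reactants: 2 1,3-bis(benzyloxy)-5-(prop-2-yn-1-yloxy)benzene
Product: 3 5,7-bis(benzyloxy)chroman-3-one
Conditions: Me4tBuXPhosAuNTf2 (5 mol %), 3,5-dichloropyridine N-oxide (1.3 equiv), DCE, rt
Reagents that add atoms: 3,5-dichloropyridine N-oxide, [O-][n+]1cc(Cl)cc(Cl)c1
Why: Gold-catalysed oxidative cyclisation of an aryl propargyl ether: the N-oxide delivers oxygen to the internal carbon of the gold-activated alkyne, and the resulting α-oxo gold carbene should be trapped by the electron-rich ortho carbon of the aryl ether (both ortho sites are equivalent) to close the six-membered ketone ring.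

Step 3
Reactants: 3 5,7-bis(benzyloxy)chroman-3-one; 4 3,4,5-tris(benzyloxy)benzoyl chloride
Product: 5 5,7-bis(benzyloxy)-2H-chromen-3-yl 3,4,5-tris(benzyloxy)benzoate
Conditions: Et3N, DMAP (cat.), CH2Cl2, −20 °C → rt
Reagents that add atoms: none
Why: Enol ester formation: soft enolisation of the β-tetralone-like ketone toward the more acidic benzylic C4 gives the arene-conjugated enolate, which the DMAP-activated acyl chloride should trap on oxygen.

Step 4
Reactants: 5 5,7-bis(benzyloxy)-2H-chromen-3-yl 3,4,5-tris(benzyloxy)benzoate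
Product: 7 5,7-bis(benzyloxy)-2-ethoxy-2H-chromen-3-yl 3,4,5-tris(benzyloxy)benzoate, via benzopyrylium salt 6 (not isolated)
Conditions: DDQ (1.1 equiv), CH2Cl2, 0 °C; then EtOH (excess), 0 °C → rt; filtration through basic alumina
Reagents that add atoms: ethanol, CCO
Why: Oxidative C–H functionalisation: DDQ abstracts hydride from the C2 methylene (bound to O1 and allylic to C3=C4) to give the aromatic, 5,7-dialkoxy-stabilised benzopyrylium ion, which ethanol should capture at C2 as the mixed O,O-acetal.

Step 5
Reactants: 8 1,3-bis(benzyloxy)benzene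
Product: 11 2,6-bis(benzyloxy)phenol, via aryllithium 9 (not isolated), via dimethyl arylboronate 10 (not isolated)
Conditions: n-BuLi, THF, 0 °C → rt; B(OMe)3, −78 °C → rt; AcOH, 30% H2O2, 0 °C → rt
Reagents that add atoms: trimethyl borate, COB(OC)OC (atoms only in intermediate 10); hydrogen peroxide, OO
Why: Directed ortho-metalation at the carbon flanked by both benzyloxy groups, borylation of the aryllithium, then peroxide-induced 1,2-aryl shift from boron to oxygen and hydrolysis (one-pot arene hydroxylation).

Step 6
Reactants: 11 2,6-bis(benzyloxy)phenol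
Product: 12 4-bromo-2,6-bis(benzyloxy)phenol
Conditions: NBS (1.0 equiv), CHCl3, −40 °C → rt
Reagents that add atoms: N-bromosuccinimide, O=C1CCC(=O)N1Br
Why: Electrophilic aromatic bromination directed para to the free phenolic OH, the pattern established for 2,6-dialkoxyphenols; low temperature and one equivalent of NBS should suppress attack ortho to the ethers.

Step 7
Reactants: 12 4-bromo-2,6-bis(benzyloxy)phenol; 4 3,4,5-tris(benzyloxy)benzoyl chloride
Product: 13 2,6-bis(benzyloxy)-4-bromophenyl 3,4,5-tris(benzyloxy)benzoate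
Conditions: Et3N, DMAP (cat.), CH2Cl2, 0 °C → rt
Reagents that add atoms: none
Why: DMAP-catalysed acylation of the phenol by the acid chloride (nucleophilic catalysis through the acylpyridinium ion).

Step 8
Reactants: 13 2,6-bis(benzyloxy)-4-bromophenyl 3,4,5-tris(benzyloxy)benzoate
Product: 14 2,6-bis(benzyloxy)-4-(4,4,5,5-tetramethyl-1,3,2-dioxaborolan-2-yl)phenyl 3,4,5-tris(benzyloxy)benzoate
Conditions: B2pin2, Pd(dppf)Cl2 (3 mol %), KOAc, 1,4-dioxane, 80 °C
Reagents that add atoms: bis(pinacolato)diboron, CC1(C)OB(OC1(C)C)B1OC(C)(C)C(C)(C)O1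
Why: Miyaura borylation (oxidative addition of the aryl bromide, acetate-assisted transmetalation with the diboron, reductive elimination); KOAc in dioxane should leave the hindered aryl ester and the benzyl ethers untouched.

Step 9
Reactants: 14 2,6-bis(benzyloxy)-4-(4,4,5,5-tetramethyl-1,3,2-dioxaborolan-2-yl)phenyl 3,4,5-tris(benzyloxy)benzoate
Product: 15 [3,5-bis(benzyloxy)-4-{[3,4,5-tris(benzyloxy)benzoyl]oxy}phenyl]boronic acid
Conditions: NaIO4, THF/H2O, rt; then 1 M HCl
Reagents that add atoms: water, O
Why: Oxidative deprotection of a pinacol boronate: pinacol released in the hydrolysis equilibrium is cleaved by periodate to acetone, which should drive the ester to the free boronic acid under conditions that spare the aryl gallate.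

Step 10
Reactants: 7 5,7-bis(benzyloxy)-2-ethoxy-2H-chromen-3-yl 3,4,5-tris(benzyloxy)benzoate; 15 [3,5-bis(benzyloxy)-4-{[3,4,5-tris(benzyloxy)benzoyl]oxy}phenyl]boronic acid
Product: 16 (2R)-2-[3,5-bis(benzyloxy)-4-{[3,4,5-tris(benzyloxy)benzoyl]oxy}phenyl]-5,7-bis(benzyloxy)-2H-chromen-3-yl 3,4,5-tris(benzyloxy)benzoate
Conditions: Ni(cod)2 (10 mol %), chiral TADDOL-derived phosphonite ligand (12 mol %, the antipode that delivers 2R), 1,4-dioxane/t-AmOH, rt
Reagents that add atoms: none
Why: Ionisation of the C2–OEt bond of 7, assisted by the Lewis-acidic boronic acid, together with oxidative addition to Ni(0) should give a Ni(II) η3-benzopyranyl (1-benzopyrylium) complex, to which the ethoxyboronate transfers its aryl group before C–C reductive elimination at C2 forms the C2–C1' bond. The closest known reaction type is the nickel-catalysed, base-free cross-coupling of 2-alkoxy-2H-chromenes with arylboronic acids, including its ligand-controlled enantioselective form; the 3-acyloxy substituent is the only element outside that precedent. No ring is closed in this step. The C2 stereocentre is controlled by the chiral phosphonite on nickel, which discriminates the two faces of the planar benzopyrylium unit, and the racemic configuration of 7 is erased on ionisation, so the process is stereoconvergent. The step needs attack at C2 and not C4, which the peri 5-benzyloxy group shielding C4 and the retention of C3=C4 conjugation with the A-ring should secure. It also needs chemoselectivity over the aryl and enol gallate C–O bonds, into which phosphonite-ligated Ni(0) is not expected to insert at room temperature.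

Step 11
Reactants: 16 (2R)-2-[3,5-bis(benzyloxy)-4-{[3,4,5-tris(benzyloxy)benzoyl]oxy}phenyl]-5,7-bis(benzyloxy)-2H-chromen-3-yl 3,4,5-tris(benzyloxy)benzoate
Product: 17 epigallocatechin 3,4'-di-O-gallate, (2R,3R)
Conditions: H2 (1 atm), 20% Pd(OH)2/C, THF/MeOH, rt; neutral work-up
Reagents that add atoms: none
Why: Heterogeneous syn-hydrogenation of the C3=C4 enol ester from the face opposite the pseudo-axial 2-aryl group should place H-3 trans to the aryl group and thus the 3-O-gallate cis to it (3R), as in the classical reduction of 3-oxygenated flavenes to 2,3-cis-flavan-3-ols, while the ten O-benzyl groups are removed by hydrogenolysis in the same operation.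

Compound list
1 | 3,5-bis(benzyloxy)phenol | Oc1cc(OCc2ccccc2)cc(OCc2ccccc2)c1 | starting material
2 | 1,3-bis(benzyloxy)-5-(prop-2-yn-1-yloxy)benzene | C#CCOc1cc(OCc2ccccc2)cc(OCc2ccccc2)c1 | intermediate
3 | 5,7-bis(benzyloxy)chroman-3-one | O=C1COc2cc(OCc3ccccc3)cc(OCc3ccccc3)c2C1 | intermediate
4 | 3,4,5-tris(benzyloxy)benzoyl chloride | O=C(Cl)c1cc(OCc2ccccc2)c(OCc2ccccc2)c(OCc2ccccc2)c1 | starting material
5 | 5,7-bis(benzyloxy)-2H-chromen-3-yl 3,4,5-tris(benzyloxy)benzoate | O=C(OC1=Cc2c(OCc3ccccc3)cc(OCc3ccccc3)cc2OC1)c1cc(OCc2ccccc2)c(OCc2ccccc2)c(OCc2ccccc2)c1 | intermediate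
6 | 5,7-bis(benzyloxy)-3-{[3,4,5-tris(benzyloxy)benzoyl]oxy}chromenylium 2,3-dichloro-5,6-dicyano-4-hydroxyphenolate | O=C(Oc1c[o+]c2cc(OCc3ccccc3)cc(OCc3ccccc3)c2c1)c1cc(OCc2ccccc2)c(OCc2ccccc2)c(OCc2ccccc2)c1.N#Cc1c(O)c(Cl)c(Cl)c([O-])c1C#N | intermediate (not isolated)
7 | 5,7-bis(benzyloxy)-2-ethoxy-2H-chromen-3-yl 3,4,5-tris(benzyloxy)benzoate (racemic) | CCOC1Oc2cc(OCc3ccccc3)cc(OCc3ccccc3)c2C=C1OC(=O)c1cc(OCc2ccccc2)c(OCc2ccccc2)c(OCc2ccccc2)c1 | intermediate
8 | 1,3-bis(benzyloxy)benzene | c1ccc(COc2cccc(OCc3ccccc3)c2)cc1 | starting material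
9 | [2,6-bis(benzyloxy)phenyl]lithium | [Li]c1c(OCc2ccccc2)cccc1OCc1ccccc1 | intermediate (not isolated)
10 | dimethyl [2,6-bis(benzyloxy)phenyl]boronate | COB(OC)c1c(OCc2ccccc2)cccc1OCc1ccccc1 | intermediate (not isolated)
11 | 2,6-bis(benzyloxy)phenol | Oc1c(OCc2ccccc2)cccc1OCc1ccccc1 | intermediate
12 | 4-bromo-2,6-bis(benzyloxy)phenol | Oc1c(OCc2ccccc2)cc(Br)cc1OCc1ccccc1 | intermediate
13 | 2,6-bis(benzyloxy)-4-bromophenyl 3,4,5-tris(benzyloxy)benzoate | O=C(Oc1c(OCc2ccccc2)cc(Br)cc1OCc1ccccc1)c1cc(OCc2ccccc2)c(OCc2ccccc2)c(OCc2ccccc2)c1 | intermediate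
14 | 2,6-bis(benzyloxy)-4-(4,4,5,5-tetramethyl-1,3,2-dioxaborolan-2-yl)phenyl 3,4,5-tris(benzyloxy)benzoate | CC1(C)OB(OC1(C)C)c1cc(OCc2ccccc2)c(OC(=O)c2cc(OCc3ccccc3)c(OCc3ccccc3)c(OCc3ccccc3)c2)c(OCc2ccccc2)c1 | intermediate
15 | [3,5-bis(benzyloxy)-4-{[3,4,5-tris(benzyloxy)benzoyl]oxy}phenyl]boronic acid | OB(O)c1cc(OCc2ccccc2)c(OC(=O)c2cc(OCc3ccccc3)c(OCc3ccccc3)c(OCc3ccccc3)c2)c(OCc2ccccc2)c1 | intermediate
16 | (2R)-2-[3,5-bis(benzyloxy)-4-{[3,4,5-tris(benzyloxy)benzoyl]oxy}phenyl]-5,7-bis(benzyloxy)-2H-chromen-3-yl 3,4,5-tris(benzyloxy)benzoate | O=C(Oc1c(OCc2ccccc2)cc([C@H]2Oc3cc(OCc4ccccc4)cc(OCc4ccccc4)c3C=C2OC(=O)c2cc(OCc3ccccc3)c(OCc3ccccc3)c(OCc3ccccc3)c2)cc1OCc1ccccc1)c1cc(OCc2ccccc2)c(OCc2ccccc2)c(OCc2ccccc2)c1 | intermediate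
17 | epigallocatechin 3,4'-di-O-gallate, (2R,3R) | O=C(Oc1c(O)cc([C@H]2Oc3cc(O)cc(O)c3C[C@H]2OC(=O)c2cc(O)c(O)c(O)c2)cc1O)c1cc(O)c(O)c(O)c1 | target

Total step count: 11 steps.
Longest linear sequence: 7 steps (steps 5, 6, 7, 8, 9, 10, 11, from 1,3-bis(benzyloxy)benzene 8). The other branch runs through steps 1–4 and joins at step 10.

Steps most likely to fail

1. Step 10 (key step). The chiral ligand may discriminate the two faces of the 3-acyloxybenzopyrylium–nickel intermediate poorly, because the 3-substituent and the 5-benzyloxy group are absent from the precedents. Transmetalation of the bulky, ester-bearing boronic acid may also be slow, which would let uncatalysed background addition or attack at C4 compete. The fallback changes the activation mode from nickel cross-coupling to metal-free chiral boronate addition to the oxocarbenium ion. It sets out from boronic acid 15, which is esterified with ethanol (toluene, 4 Å molecular sieves, azeotropic removal of water) to diethyl [3,5-bis(benzyloxy)-4-{[3,4,5-tris(benzyloxy)benzoyl]oxy}phenyl]boronate F1. F1 is then added to acetal 7 in EtOAc at −20 °C with a catalytic tartaric-acid-derived amido acid (chiral diol Brønsted acid) and Ce(OTf)4 or Yb(OTf)3. The lanthanide ionises 7, and the chiral dioxaborolane formed by ligand exchange on boron should deliver the aryl group to C2 from one face. The fallback comes back to the route at 16.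

2. Step 11. Palladium may shift the C3=C4 double bond into the C2=C3 position before hydrogen is added, which would erase the C2 configuration. Hydrogenolysis of the allylic and benzylic C2–O1 bond or of the enol C3–O bond may also precede saturation. After debenzylation the 4'-gallate could migrate to a neighbouring free 3'-hydroxyl if the medium is not kept neutral to slightly acidic. The fallback separates the two events and sets out from 16. Homogeneous hydrogenation with a cationic iridium N,P catalyst of the Crabtree type (H2, CH2Cl2, rt), which does not cleave C–O bonds and isomerises little, should give (2R,3R)-2-[3,5-bis(benzyloxy)-4-{[3,4,5-tris(benzyloxy)benzoyl]oxy}phenyl]-5,7-bis(benzyloxy)chroman-3-yl 3,4,5-tris(benzyloxy)benzoate F2 by addition anti to the 2-aryl group. F2 is then debenzylated with H2 and Pd(OH)2/C in THF/MeOH, the established last step for perbenzylated flavan-3-ol gallates. The fallback comes back to the route at 17.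

3. Step 4. The quinone may over-oxidise the electron-rich chromene or form covalent adducts with the benzopyrylium ion. The acidic hydroquinone by-product may also promote ethanolysis of the enol ester or re-ionisation and hydrolysis of the acetal during isolation. The fallback replaces the quinone dehydrogenation by carbocation hydride transfer with isolation of the aromatic salt, and sets out from 5. Trityl tetrafluoroborate in CH2Cl2 at rt should abstract hydride from C2, and addition of Et2O should precipitate 5,7-bis(benzyloxy)-3-{[3,4,5-tris(benzyloxy)benzoyl]oxy}chromenylium tetrafluoroborate F3, free of oxidant and acid. The salt is then treated with ethanol and 2,6-lutidine in CH2Cl2 at 0 °C to give the acetal. The fallback comes back to the route at 7.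

Further compounds
F1 | step 10 | diethyl [3,5-bis(benzyloxy)-4-{[3,4,5-tris(benzyloxy)benzoyl]oxy}phenyl]boronate | CCOB(OCC)c1cc(OCc2ccccc2)c(OC(=O)c2cc(OCc3ccccc3)c(OCc3ccccc3)c(OCc3ccccc3)c2)c(OCc2ccccc2)c1
F2 | step 11 | (2R,3R)-2-[3,5-bis(benzyloxy)-4-{[3,4,5-tris(benzyloxy)benzoyl]oxy}phenyl]-5,7-bis(benzyloxy)chroman-3-yl 3,4,5-tris(benzyloxy)benzoate | O=C(Oc1c(OCc2ccccc2)cc([C@H]2Oc3cc(OCc4ccccc4)cc(OCc4ccccc4)c3C[C@H]2OC(=O)c2cc(OCc3ccccc3)c(OCc3ccccc3)c(OCc3ccccc3)c2)cc1OCc1ccccc1)c1cc(OCc2ccccc2)c(OCc2ccccc2)c(OCc2ccccc2)c1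
F3 | step 4 | 5,7-bis(benzyloxy)-3-{[3,4,5-tris(benzyloxy)benzoyl]oxy}chromenylium tetrafluoroborate | O=C(Oc1c[o+]c2cc(OCc3ccccc3)cc(OCc3ccccc3)c2c1)c1cc(OCc2ccccc2)c(OCc2ccccc2)c(OCc2ccccc2)c1.F[B-](F)(F)F
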